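**Retrosynthetic overview**
- The target is the C2-symmetric syn head-to-tail cyclobutane dimer of the angular pyranocoumarin seselin. Both 2,2-dimethyl-2H-pyran rings are cut last, each across its C3'=C4' double bond and its O–CMe2 bond, leaving a bis(salicylaldehyde) dilactone and two 2-methylprop-1-enyl units.
- Enabling feature: on each benzo ring the pyran oxygen (on C7) and the pyran carbon C4' (on C8) are ortho, so C7–OH/C8–CHO is a salicylaldehyde. The other oxygen ortho to C8 (O1) is locked in the six-membered lactone, so a twofold borono-Mannich/oxa-6π cascade can only close the angular pyran rings.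
- The cyclobutane, both cis-fused lactone rings, all four stereocentres and the C2 chirality come from one enantioselective Lewis-acid-catalysed [2+2] photodimerisation of a protected 8-(hydroxymethyl)umbelliferone, run before any photoactive chromene C=C bond exists.
- The C8 carbon is put on umbelliferone by Duff formylation and parked at the alcohol level as a benzyl ether during the photochemistry.
- Ring order: pyranone ring (bought) → cyclobutane (step 4) → both pyran rings (step 7).

Key step: step 7

Remark: coumarin numbering is used for every intermediate (pyran atoms primed); the sense of induction in step 4 is assumed to follow face shielding by the boron-bound catalyst, so the catalyst antipode that leaves the C3-Re/C4-Si face of the bound lactone open is the one to be selected.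

**Step 1**
Reactants: 1 umbelliferone (7-hydroxycoumarin); 2 hexamethylenetetramine
Product: 4 8-formyl-7-hydroxycoumarin, via aldimine 3 (not isolated)
Conditions: 2 (3 equiv), CF3CO2H, 90 °C; then aq. HCl, 60 °C
Reagents that add atoms: hexamethylenetetramine, C1N2CN3CN1CN(C2)C3; water, O
Why: Duff formylation, in which the C7 hydroxyl directs the methyleneiminium electrophile to C8 (the ortho position favoured by the fixed C7–C8 double-bond character of the coumarin) and acid hydrolysis of the benzylic iminium releases the aldehyde; no stereocentre is formed.

**Step 2**
Reactants: 4 8-formyl-7-hydroxycoumarin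
Product: 5 7-hydroxy-8-(hydroxymethyl)coumarin
Conditions: NaBH4, THF–MeOH, 0 °C; aq. NH4Cl
Reagents that add atoms: none
Why: Chemoselective hydride reduction of the aryl aldehyde at 0 °C should leave the conjugated lactone intact and takes the formyl carbon to the alcohol level, where it neither binds the Lewis acid of step 4 strongly nor quenches the excited state by proton transfer.

**Step 3**
Reactants: 5 7-hydroxy-8-(hydroxymethyl)coumarin; 6 benzyl bromide
Product: 7 7-(benzyloxy)-8-[(benzyloxy)methyl]coumarin
Conditions: NaH (2.3 equiv), BnBr (2.5 equiv), n-Bu4NI (cat.), DMF, 0 °C to rt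
Reagents that add atoms: benzyl bromide, BrCc1ccccc1
Why: Williamson etherification of the phenoxide and the primary alkoxide should give two Lewis-acid-stable, photochemically silent benzyl ethers, leaving the lactone carbonyl as the only strongly basic site and allowing neutral removal later.

**Step 4**
Reactants: 7 7-(benzyloxy)-8-[(benzyloxy)methyl]coumarin (two molecules)
Product: 8 syn head-to-tail cyclobutane dimer of 7 (tetrabenzyl ether)
Conditions: hν (366 nm), AlBr3-activated chiral oxazaborolidine (50 mol%; catalyst antipode chosen to give 3S,4R in each unit; made in situ from α,α-diphenylprolinol, 2,4,6-trifluorophenylboronic acid and AlBr3), CH2Cl2, −75 °C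
Reagents that add atoms: none
Why: Proposed new method: enantioselective Lewis-acid-catalysed [2+2] photodimerisation, in which the chiral acid binds the lactone carbonyl of one molecule of 7, shifts its absorption so that only the complex is excited at 366 nm, and shields its C3-Si/C4-Re face; a free, more electron-rich molecule of 7 then adds to the open C3-Re/C4-Si face in the donor–acceptor sandwich that places the electrophilic C4 of the bound partner over the nucleophilic C3 of the free one (head-to-tail, with the bulky 7,8-substituents pointing apart); the cis C3=C4 geometry sets both cis ring fusions, the sandwich sets syn, and the catalyst sets the absolute configuration of all four stereocentres (3S,4R in each unit); the closest known reaction types are the BF3-promoted photodimerisation of coumarin to its syn head-to-tail dimer and the enantioselective intramolecular [2+2] photocycloaddition of coumarins with AlBr3-activated oxazaborolidines.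

**Step 5**
Reactants: 8 syn head-to-tail dimer (tetrabenzyl ether)
Product: 9 syn head-to-tail dimer of 7-hydroxy-8-(hydroxymethyl)-3,4-dihydrocoumarin (tetraol)
Conditions: H2 (1 atm), 10% Pd/C, EtOAc–THF, rt
Reagents that add atoms: none
Why: Neutral hydrogenolysis of the four benzyl ethers should free both phenols and both benzylic alcohols without opening the aryl lactones (the only route to racemisation), since the dimer has no other reducible group.

**Step 6**
Reactants: 9 tetraol
Product: 10 syn head-to-tail dimer of 8-formyl-7-hydroxy-3,4-dihydrocoumarin (bis(salicylaldehyde) dilactone)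
Conditions: activated MnO2 (excess), EtOAc, rt
Reagents that add atoms: none
Why: MnO2 oxidises the electron-rich ortho-hydroxybenzylic alcohols selectively to the hydrogen-bonded salicylaldehydes under neutral conditions, leaving phenols, lactones and stereocentres untouched.

**Step 7**
Reactants: 10 bis(salicylaldehyde) dilactone; 11 2-methylprop-1-enylboronic acid
Product: 14 target (syn head-to-tail cyclobutane dimer of seselin), via bis(allylic dibenzylamine) 12 (not isolated), via bis(ortho-quinone methide) 13 (not isolated)
Conditions: 11 (3 equiv), Bn2NH (40 mol%), 1,4-dioxane, 90 °C
Reagents that add atoms: 2-methylprop-1-enylboronic acid, CC(C)=CB(O)O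
Why: Each C8 aldehyde condenses reversibly with Bn2NH to an iminium ion held next to the C7 phenol, the phenol binds the boronic acid as a tetracoordinate boronate, and the 2-methylprop-1-enyl group migrates from boron to the iminium carbon inside this chelate (new C4'–C3' bond, bis(allylic amine) 12). Thermal loss of Bn2NH, which returns to the cycle, gives the ortho-quinone methide dienone 13, and a thermal disrotatory oxa-6π electrocyclisation closes each pyran ring through the new O–CMe2 bond and restores the arene, so four bonds and two rings should form in one flask. The closest known reaction type is the amine-catalysed Petasis (borono-Mannich) synthesis of 2H-chromenes from salicylaldehydes and alkenylboronic acids. No stereocentre is created, because the ring-closing carbon is CMe2, and the four cyclobutane centres are spectators that cannot epimerise, since each six-membered lactone can only be cis-fused to the four-membered ring. The step needs regioselectivity between the two oxygens ortho to C8 and chemoselectivity for the aldehydes over the aryl lactones: the first is secured because O1 is acylated within the lactone, so only the free C7 hydroxyl can carry boron and close the ring (angular pyran only); the second rests on the low nucleophilicity and catalytic loading of the hindered secondary amine, which engages the hydrogen-bond-activated aldehyde reversibly and faster than it can be acylated.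

**Compound list**
1 | umbelliferone (7-hydroxy-2H-chromen-2-one) | Oc1ccc2ccc(=O)oc2c1 | starting material
2 | hexamethylenetetramine | C1N2CN3CN1CN(C2)C3 | starting material
3 | 7-hydroxy-8-(iminomethyl)coumarin, the Duff benzylic imine drawn in its simplest N-unsubstituted form (not isolated) | N=Cc1c(O)ccc2ccc(=O)oc12 | intermediate
4 | 8-formyl-7-hydroxycoumarin (7-hydroxy-2-oxo-2H-chromene-8-carbaldehyde) | O=Cc1c(O)ccc2ccc(=O)oc12 | intermediate
5 | 7-hydroxy-8-(hydroxymethyl)coumarin | OCc1c(O)ccc2ccc(=O)oc12 | intermediate
6 | benzyl bromide | BrCc1ccccc1 | starting material
7 | 7-(benzyloxy)-8-[(benzyloxy)methyl]coumarin | O=c1ccc2ccc(OCc3ccccc3)c(COCc3ccccc3)c2o1 | intermediate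
8 | syn head-to-tail [2+2] dimer of 7: C2-symmetric cyclobutane with two cis-fused 3,4-dihydrocoumarin lactones, C3 of each unit bonded to C4 of the other, all four cyclobutane hydrogens on one face, 3S,4R in both units; 7,7'-bis(benzyloxy), 8,8'-bis[(benzyloxy)methyl] | C(OCc1ccccc1)c1c(OCc2ccccc2)ccc2c1OC(=O)[C@H]1[C@@H]2[C@H]2C(=O)Oc3c(COCc4ccccc4)c(OCc4ccccc4)ccc3[C@H]21 | intermediate
9 | same syn head-to-tail dilactone core and configuration; 7,7'-dihydroxy, 8,8'-bis(hydroxymethyl) (tetraol) | OCc1c(O)ccc2c1OC(=O)[C@H]1[C@@H]2[C@H]2C(=O)Oc3c(CO)c(O)ccc3[C@H]21 | intermediate
10 | same core and configuration; 7,7'-dihydroxy, 8,8'-diformyl (bis(salicylaldehyde) dilactone) | O=Cc1c(O)ccc2c1OC(=O)[C@H]1[C@@H]2[C@H]2C(=O)Oc3c(C=O)c(O)ccc3[C@H]21 | intermediate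
11 | 2-methylprop-1-enylboronic acid | CC(C)=CB(O)O | starting material
12 | same core and configuration; 7,7'-dihydroxy, each C8 carrying CH(NBn2)–CH=CMe2, configuration at the two aminated carbons undefined (not isolated) | CC(C)=CC(N(Cc1ccccc1)Cc1ccccc1)c1c(O)ccc2c1OC(=O)[C@H]1[C@@H]2[C@H]2C(=O)Oc3c(C(C=C(C)C)N(Cc4ccccc4)Cc4ccccc4)c(O)ccc3[C@H]21 | intermediate
13 | same cyclobutane dilactone core; each benzo ring as the ortho-quinone methide (C7=O, C8=CH–CH=CMe2), alkene geometry undefined (not isolated) | CC(C)=CC=C1C(=O)C=CC2=C1OC(=O)[C@H]1[C@@H]2[C@H]2C(=O)OC3=C(C=CC(=O)C3=CC=C(C)C)[C@H]21 | intermediate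
14 | CNP0167575.1: syn head-to-tail cyclobutane dimer of seselin, two 2,2-dimethyl-2H-pyran rings fused at C7–C8 (O on C7), all four cyclobutane hydrogens cis, 3S,4R in both units | CC1(C)C=Cc2c(ccc3c2OC(=O)[C@H]2[C@@H]3[C@H]3C(=O)Oc4c5c(ccc4[C@H]32)OC(C)(C)C=C5)O1 | target

**Step count**
Total steps: 7. Longest linear sequence: 7 steps (1 → 4 → 5 → 7 → 8 → 9 → 10 → 14).

**Steps most likely to fail**

1. Step 4 (Proposed new method). What may go wrong: loss of regio- or facial control, because an uncatalysed background reaction or a triplet pathway of the complex could give head-to-head or anti dimers or low enantiomeric purity. Fallback with known chemistry, setting out from 7 and coming back at 8: irradiation of 7 at 350 nm in CH2Cl2 with achiral BF3·OEt2, the Lewis-acid photodimerisation known to turn coumarin into its syn head-to-tail dimer, should give the racemate, that is 8 together with its mirror image ent-8 F1. The two enantiomers are then separated by preparative HPLC on a polysaccharide chiral stationary phase, and 8 goes on to step 5.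

2. Step 7 (key step). What may go wrong: aminolysis of the strained aryl lactones by the amine catalyst, or slow transfer of the trisubstituted alkenyl group that stalls after one annulation. Fallback without amine or base, setting out from 9 (step 6 is skipped) and coming back at 14: heating tetraol 9 with excess 2-methylpropene in toluene in a sealed tube (150–170 °C) should dehydrate each ortho-hydroxybenzyl alcohol to an ortho-quinone methide. This is trapped by inverse-demand hetero-Diels–Alder addition, with oxygen bonding to the dimethyl-substituted carbon, to give the bis(3',4'-dihydropyran) dimer of 3',4'-dihydroseselin F2. DDQ in refluxing 1,4-dioxane then dehydrogenates each 2,2-dimethylchroman to the chromene, giving 14.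

3. Step 5. What may go wrong: over-hydrogenolysis of the liberated ortho-hydroxybenzylic C–O bonds to methyl groups. Fallback that avoids reducing conditions, setting out from 8 and coming back at 10 (step 6 is skipped): DDQ in wet 1,2-dichloroethane (60 °C) should oxidise the two electron-rich ArCH2–OBn ethers directly to aldehydes with loss of benzyl alcohol, giving the 7,7'-bis(benzyloxy)-8,8'-diformyl dimer F3. BCl3 (CH2Cl2, −78 °C) then removes the two phenolic benzyl groups by chelation to the ortho formyl groups, giving 10.

**Further compounds**
F1 | step 4 | ent-8, mirror image of the tetrabenzyl syn head-to-tail dimer | C(OCc1ccccc1)c1c(OCc2ccccc2)ccc2c1OC(=O)[C@@H]1[C@H]2[C@@H]2C(=O)Oc3c(COCc4ccccc4)c(OCc4ccccc4)ccc3[C@@H]21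
F2 | step 7 | syn head-to-tail cyclobutane dimer of 3',4'-dihydroseselin (bis(2,2-dimethylchroman) analogue of 14, same configuration) | CC1(C)CCc2c(ccc3c2OC(=O)[C@H]2[C@@H]3[C@H]3C(=O)Oc4c5c(ccc4[C@H]32)OC(C)(C)CC5)O1
F3 | step 5 | syn head-to-tail dimer of 7-(benzyloxy)-8-formyl-3,4-dihydrocoumarin (same configuration as 8) | O=Cc1c(OCc2ccccc2)ccc2c1OC(=O)[C@H]1[C@@H]2[C@H]2C(=O)Oc3c(C=O)c(OCc4ccccc4)ccc3[C@H]21
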